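**Strategy.** The target is disconnected at the C8–C9 bond of ring B (labdane numbering: C1 bears the acetate, C4 the ester, C5 and C10 are the ring fusion, C17 is the methylene carbon on C8, C11 the first side-chain carbon on C9). Because the exocyclic C8=C17 alkene is attached to a C9 that can carry a formyl carbon (C11), C9 can act as an enol ether carbon and C8 as the inner carbon of a C8≡C17 alkyne. A single cationic-gold cyclisation then closes ring B, creates the methylene group and sets C9. Its substrate is a monocyclic ring A carrying all four other stereocentres, a but-3-ynyl chain on C5 and a silyl enol ether on C10.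

Key step: step 11

Remark: ring atoms are called by their labdane numbers in every step, also in the monocyclic intermediates (C18 methyl and C19 carbonyl on C4, C20 methyl on C10).
Assumption: the (R)-configured oxazaborolidinium catalyst of step 3 is taken to expose the face of bound methacrolein that leads to 7; if the facial sense proves opposite, its enantiomer is used and nothing else changes.
Remark: silylation next to the quaternary C10 should give mainly the E enol ether drawn for 15; a Z isomer would converge on the same product, since the geometry is erased in step 11.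

Step 1
Reactants: 1 pent-4-yn-1-ol; 2 3-(triphenylphosphoranylidene)butan-2-one
Product: 4 (3E)-3-methyloct-3-en-7-yn-2-one, via pent-4-ynal 3 (not isolated)
Conditions: IBX, EtOAc, 75 °C; filter; then 2, EtOAc, 75 °C
Reagents that add atoms: none
Why: oxidation with 2-iodoxybenzoic acid gives the volatile aldehyde, which is trapped in solution by a Wittig reaction with a ketone-stabilised α-methyl ylide, a reagent class that should give the E trisubstituted enone, while the terminal alkyne is inert to both reagents.

Step 2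
Reactants: 4 (3E)-3-methyloct-3-en-7-yn-2-one
Product: 5 triisopropyl{[(3E)-3-methylocta-1,3-dien-7-yn-2-yl]oxy}silane
Conditions: TIPSOTf, Et3N, CH2Cl2, 0 °C
Reagents that add atoms: triisopropylsilyl trifluoromethanesulfonate, CC(C)[Si](C(C)C)(C(C)C)OS(=O)(=O)C(F)(F)F
Why: soft enolisation (O-silylation, then deprotonation of the acetyl methyl group by the amine) should give the cross-conjugated 2-silyloxy diene and leave the E alkene and the alkyne untouched.

Step 3
Reactants: 5 triisopropyl{[(3E)-3-methylocta-1,3-dien-7-yn-2-yl]oxy}silane; 6 methacrolein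
Product: 7 (1R,2S)-2-(but-3-yn-1-yl)-1,3-dimethyl-4-[(triisopropylsilyl)oxy]cyclohex-3-ene-1-carbaldehyde
Conditions: (R)-B-(o-tolyl)-α,α-diphenylprolinol oxazaborolidine·HNTf2 (15 mol %), CH2Cl2, −78 → −40 °C
Reagents that add atoms: none
Why: in this enantioselective Diels–Alder reaction of an α-substituted acrolein bound to a chiral oxazaborolidinium cation, the silyloxy group and the C5 chain both direct the methacrolein CH2 to the diene CH2 terminus (bonds C2–C3 and C4–C5), endo approach of the formyl group should place it cis to the butynyl chain so that C4 and C5 are set together, and the catalyst fixes the absolute configuration by shielding one face of the dienophile.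

Step 4
Reactants: 7 (1R,2S)-2-(but-3-yn-1-yl)-1,3-dimethyl-4-[(triisopropylsilyl)oxy]cyclohex-3-ene-1-carbaldehyde; 8 allyl bromide
Product: 9 (1R,2R,3S)-2-(but-3-yn-1-yl)-1,3-dimethyl-4-oxo-3-(prop-2-en-1-yl)cyclohexane-1-carbaldehyde
Conditions: TASF, 8 (excess), THF, −78 → 0 °C
Reagents that add atoms: none
Why: in this regiospecific enolate alkylation, fluoride cleaves the silyl enol ether to the tetrasubstituted C1–C10 enolate, which should be allylated at C10 on the face anti to the pseudoaxial butynyl chain on C5 (allyl trans to the chain), the hindered non-enolisable aldehyde being outcompeted by the excess of allyl bromide.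

Step 5
Reactants: 9 (1R,2R,3S)-2-(but-3-yn-1-yl)-1,3-dimethyl-4-oxo-3-(prop-2-en-1-yl)cyclohexane-1-carbaldehyde
Product: 10 (1R,2S,3S)-2-(but-3-yn-1-yl)-1,3-dimethyl-4-oxo-3-(prop-2-en-1-yl)cyclohexane-1-carboxylic acid
Conditions: NaClO2, NaH2PO4, 2-methylbut-2-ene, t-BuOH/H2O, rt
Reagents that add atoms: sodium chlorite, [Na+].[O-]Cl=O
Why: Pinnick oxidation should convert the hindered aldehyde into the acid without touching the ketone, the alkyne or the monosubstituted alkene, because the scavenger alkene removes the hypochlorous acid formed.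

Step 6
Reactants: 10 (1R,2S,3S)-2-(but-3-yn-1-yl)-1,3-dimethyl-4-oxo-3-(prop-2-en-1-yl)cyclohexane-1-carboxylic acid
Product: 11 methyl (1R,2S,3S)-2-(but-3-yn-1-yl)-1,3-dimethyl-4-oxo-3-(prop-2-en-1-yl)cyclohexane-1-carboxylate
Conditions: MeI, K2CO3, DMF, rt
Reagents that add atoms: iodomethane, CI
Why: O-alkylation of the carboxylate (SN2 at methyl) is insensitive to the crowding around the quaternary C4 that would slow an acid-catalysed esterification.

Step 7
Reactants: 11 methyl (1R,2S,3S)-2-(but-3-yn-1-yl)-1,3-dimethyl-4-oxo-3-(prop-2-en-1-yl)cyclohexane-1-carboxylate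
Product: 12 methyl (1R,2S,3S,4S)-2-(but-3-yn-1-yl)-4-hydroxy-1,3-dimethyl-3-(prop-2-en-1-yl)cyclohexane-1-carboxylate
Conditions: NaBH4, MeOH, −20 → 0 °C
Reagents that add atoms: none
Why: in this borohydride reduction the small hydride should attack the C1 ketone along the axial trajectory of the chair that has the C10 methyl axial, on the face away from that methyl, giving the equatorial alcohol cis to the C10 methyl while the hindered ester is not reduced.

Step 8
Reactants: 12 methyl (1R,2S,3S,4S)-2-(but-3-yn-1-yl)-4-hydroxy-1,3-dimethyl-3-(prop-2-en-1-yl)cyclohexane-1-carboxylate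
Product: 13 methyl (1R,2S,3S,4S)-4-(acetyloxy)-2-(but-3-yn-1-yl)-1,3-dimethyl-3-(prop-2-en-1-yl)cyclohexane-1-carboxylate
Conditions: Ac2O, pyridine, DMAP (cat.), CH2Cl2, rt
Reagents that add atoms: acetic anhydride, CC(=O)OC(C)=O
Why: DMAP-catalysed acylation installs the acetate of the target on the equatorial alcohol before the C11 aldehyde is unveiled, which excludes lactol formation later.

Step 9
Reactants: 13 methyl (1R,2S,3S,4S)-4-(acetyloxy)-2-(but-3-yn-1-yl)-1,3-dimethyl-3-(prop-2-en-1-yl)cyclohexane-1-carboxylate
Product: 14 methyl (1R,2S,3S,4S)-4-(acetyloxy)-2-(but-3-yn-1-yl)-1,3-dimethyl-3-(2-oxoethyl)cyclohexane-1-carboxylate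
Conditions: OsO4 (2 mol %), NaIO4, 2,6-lutidine, dioxane/H2O 3:1, rt
Reagents that add atoms: osmium tetroxide, O=[Os](=O)(=O)=O (transfers the oxygen); sodium periodate, [Na+].[O-]I(=O)(=O)=O (reoxidant and source of that oxygen)
Why: Lemieux–Johnson cleavage (dihydroxylation, then glycol fission) removes the terminal carbon of the allyl group to leave the C11 aldehyde, OsO4 reacting far faster with the monosubstituted alkene than with the terminal alkyne.

Step 10
Reactants: 14 methyl (1R,2S,3S,4S)-4-(acetyloxy)-2-(but-3-yn-1-yl)-1,3-dimethyl-3-(2-oxoethyl)cyclohexane-1-carboxylate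
Product: 15 methyl (1R,2S,3R,4S)-4-(acetyloxy)-2-(but-3-yn-1-yl)-1,3-dimethyl-3-[(E)-2-{[tri(propan-2-yl)silyl]oxy}ethenyl]cyclohexane-1-carboxylate
Conditions: TIPSOTf, Et3N, CH2Cl2, 0 °C → rt
Reagents that add atoms: triisopropylsilyl trifluoromethanesulfonate, CC(C)[Si](C(C)C)(C(C)C)OS(=O)(=O)C(F)(F)F
Why: soft enolisation of the aldehyde can only occur toward C9 because C10 is quaternary, and the bulky silyl group should favour the E enol ether and make it resistant to hydrolysis.

Step 11
Reactants: 15 methyl (1R,2S,3R,4S)-4-(acetyloxy)-2-(but-3-yn-1-yl)-1,3-dimethyl-3-[(E)-2-{[tri(propan-2-yl)silyl]oxy}ethenyl]cyclohexane-1-carboxylate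
Product: 16 methyl (1R,4S,4aR,5R,8aS)-4-(acetyloxy)-5-formyl-1,4a-dimethyl-6-methylidenedecahydronaphthalene-1-carboxylate
Conditions: (Ph3P)AuCl (10 mol %), AgBF4 (10 mol %), PhMe/MeOH 10:1, 25 → 40 °C
Reagents that add atoms: none
Why: Cationic triphenylphosphinegold (monovalent gold) π-coordinates the terminal C8≡C17 alkyne and C9 of the silyl enol ether attacks the internal carbon C8 anti to the metal, giving a vinylgold species and a silyloxocarbenium ion at C11; methanol then takes the silyl group and protonates the C17–Au bond, releasing the C8=C17 methylene, the C11 aldehyde and the catalyst. The closest known reaction type is the gold-catalysed Conia-ene-type carbocyclisation of silyl enol ethers onto alkynes. Ring B closes in the 6-exo-dig mode, which the terminal alkyne secures over 7-endo because positive charge builds up at its substituted carbon. C9 should be set by a chair transition state built on the trans-diequatorial C5 and C10 arms of ring A, in which the enol ether reacts through the rotamer whose C9=C11 bond eclipses the C10 methyl, so that C11 becomes equatorial and H9 axial on the face opposite that methyl. The step needs C–C bond formation to outrun loss of the silyl group, which the bulky triisopropylsilyl group should secure, and it needs kinetic control at C9, because the equatorial formyl group lies syn-pentane to the equatorial C1 acetate and next to the methylene group and need not be the more stable epimer. The β,γ-unsaturated aldehyde is therefore kept away from acid and base and is homologated at once.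

Step 12
Reactants: 16 methyl (1R,4S,4aR,5R,8aS)-4-(acetyloxy)-5-formyl-1,4a-dimethyl-6-methylidenedecahydronaphthalene-1-carboxylate
Product: 18 methyl (1R,4S,4aS,5R,8aS)-4-(acetyloxy)-1,4a-dimethyl-6-methylidene-5-(2-oxoethyl)decahydronaphthalene-1-carboxylate, via methyl enol ether 17 (not isolated)
Conditions: MeOCH2PPh3Cl, KHMDS, THF, −78 → 0 °C; then 2 M aq. HCl, rt
Reagents that add atoms: (methoxymethylidene)triphenylphosphorane, COC=P(c1ccccc1)(c1ccccc1)c1ccccc1, made in the flask from (methoxymethyl)triphenylphosphonium chloride, COC[P+](c1ccccc1)(c1ccccc1)c1ccccc1.[Cl-]; water, O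
Why: Wittig methoxymethylenation at low temperature with no excess base, followed by acid hydrolysis of the enol ether in the same flask, adds C12 as an aldehyde and moves the carbonyl out of conjugative reach of C8=C17, after which C9 is no longer epimerisable.

Step 13
Reactants: 18 methyl (1R,4S,4aS,5R,8aS)-4-(acetyloxy)-1,4a-dimethyl-6-methylidene-5-(2-oxoethyl)decahydronaphthalene-1-carboxylate; 19 2-(triphenylphosphoranylidene)propanal
Product: 20 methyl (1R,4S,4aS,5R,8aS)-4-(acetyloxy)-1,4a-dimethyl-5-[(2E)-3-methyl-4-oxobut-2-en-1-yl]-6-methylidenedecahydronaphthalene-1-carboxylate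
Conditions: PhMe, 90 °C
Reagents that add atoms: none
Why: the Wittig reaction of a formyl-stabilised α-methyl ylide with an unhindered aliphatic aldehyde should give the trisubstituted enal as the E isomer, which sets the C12=C13 geometry.

Step 14
Reactants: 20 methyl (1R,4S,4aS,5R,8aS)-4-(acetyloxy)-1,4a-dimethyl-5-[(2E)-3-methyl-4-oxobut-2-en-1-yl]-6-methylidenedecahydronaphthalene-1-carboxylate
Product: 21 methyl (1R,4S,4aS,5R,8aS)-4-(acetyloxy)-1,4a-dimethyl-6-methylidene-5-[(2E)-3-methylpenta-2,4-dien-1-yl]decahydronaphthalene-1-carboxylate (CNP0235031.1)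
Conditions: Ph3PCH3Br, KHMDS, THF, −78 → 0 °C
Reagents that add atoms: methylidenetriphenylphosphorane, C=P(c1ccccc1)(c1ccccc1)c1ccccc1, made in the flask from methyltriphenylphosphonium bromide, C[P+](c1ccccc1)(c1ccccc1)c1ccccc1.[Br-]
Why: Wittig methylenation of the enal should be much faster than attack on the acetate or the hindered methyl ester and cannot disturb the E C12=C13 alkene, so it completes the 12E,14-diene.

**Compound list**

1 | pent-4-yn-1-ol | C#CCCCO | starting material
2 | 3-(triphenylphosphoranylidene)butan-2-one | CC(=O)C(C)=P(c1ccccc1)(c1ccccc1)c1ccccc1 | starting material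
3 | pent-4-ynal | C#CCCC=O | intermediate (not isolated)
4 | (3E)-3-methyloct-3-en-7-yn-2-one | CC(=O)/C(C)=C/CCC#C | intermediate
5 | triisopropyl{[(3E)-3-methylocta-1,3-dien-7-yn-2-yl]oxy}silane | C=C(O[Si](C(C)C)(C(C)C)C(C)C)/C(C)=C/CCC#C | intermediate
6 | methacrolein (2-methylprop-2-enal) | CC(=C)C=O | starting material
7 | (1R,2S)-2-(but-3-yn-1-yl)-1,3-dimethyl-4-[(triisopropylsilyl)oxy]cyclohex-3-ene-1-carbaldehyde (formyl cis to the butynyl chain) | C#CCC[C@H]1C(C)=C(O[Si](C(C)C)(C(C)C)C(C)C)CC[C@@]1(C)C=O | intermediate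
8 | allyl bromide | C=CCBr | starting material
9 | (1R,2R,3S)-2-(but-3-yn-1-yl)-1,3-dimethyl-4-oxo-3-(prop-2-en-1-yl)cyclohexane-1-carbaldehyde (allyl trans to the butynyl chain) | C#CCC[C@H]1[C@](C)(CC=C)C(=O)CC[C@@]1(C)C=O | intermediate
10 | (1R,2S,3S)-2-(but-3-yn-1-yl)-1,3-dimethyl-4-oxo-3-(prop-2-en-1-yl)cyclohexane-1-carboxylic acid | C#CCC[C@H]1[C@](C)(CC=C)C(=O)CC[C@@]1(C)C(=O)O | intermediate
11 | methyl (1R,2S,3S)-2-(but-3-yn-1-yl)-1,3-dimethyl-4-oxo-3-(prop-2-en-1-yl)cyclohexane-1-carboxylate | C#CCC[C@H]1[C@](C)(CC=C)C(=O)CC[C@@]1(C)C(=O)OC | intermediate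
12 | methyl (1R,2S,3S,4S)-2-(but-3-yn-1-yl)-4-hydroxy-1,3-dimethyl-3-(prop-2-en-1-yl)cyclohexane-1-carboxylate (hydroxyl equatorial, cis to the C10 methyl) | C#CCC[C@H]1[C@](C)(CC=C)[C@@H](O)CC[C@@]1(C)C(=O)OC | intermediate
13 | methyl (1R,2S,3S,4S)-4-(acetyloxy)-2-(but-3-yn-1-yl)-1,3-dimethyl-3-(prop-2-en-1-yl)cyclohexane-1-carboxylate | C#CCC[C@H]1[C@](C)(CC=C)[C@@H](OC(C)=O)CC[C@@]1(C)C(=O)OC | intermediate
14 | methyl (1R,2S,3S,4S)-4-(acetyloxy)-2-(but-3-yn-1-yl)-1,3-dimethyl-3-(2-oxoethyl)cyclohexane-1-carboxylate | C#CCC[C@H]1[C@](C)(CC=O)[C@@H](OC(C)=O)CC[C@@]1(C)C(=O)OC | intermediate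
15 | methyl (1R,2S,3R,4S)-4-(acetyloxy)-2-(but-3-yn-1-yl)-1,3-dimethyl-3-[(E)-2-{[tri(propan-2-yl)silyl]oxy}ethenyl]cyclohexane-1-carboxylate (ring A alkynyl silyl enol ether, precursor of the key step) | C#CCC[C@H]1[C@](C)(/C=C/O[Si](C(C)C)(C(C)C)C(C)C)[C@@H](OC(C)=O)CC[C@@]1(C)C(=O)OC | intermediate
16 | methyl (1R,4S,4aR,5R,8aS)-4-(acetyloxy)-5-formyl-1,4a-dimethyl-6-methylidenedecahydronaphthalene-1-carboxylate (decalin C11 aldehyde, product of the key step) | O=C[C@@H]1C(=C)CC[C@H]2[C@@]1(C)[C@@H](OC(C)=O)CC[C@@]2(C)C(=O)OC | intermediate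
17 | methyl enol ether of the C12 aldehyde (5-(2-methoxyethenyl) analogue of 16; E isomer shown, either geometry hydrolyses alike) | CO/C=C/[C@@H]1C(=C)CC[C@H]2[C@@]1(C)[C@@H](OC(C)=O)CC[C@@]2(C)C(=O)OC | intermediate (not isolated)
18 | methyl (1R,4S,4aS,5R,8aS)-4-(acetyloxy)-1,4a-dimethyl-6-methylidene-5-(2-oxoethyl)decahydronaphthalene-1-carboxylate | O=CC[C@@H]1C(=C)CC[C@H]2[C@@]1(C)[C@@H](OC(C)=O)CC[C@@]2(C)C(=O)OC | intermediate
19 | 2-(triphenylphosphoranylidene)propanal | CC(C=O)=P(c1ccccc1)(c1ccccc1)c1ccccc1 | starting material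
20 | methyl (1R,4S,4aS,5R,8aS)-4-(acetyloxy)-1,4a-dimethyl-5-[(2E)-3-methyl-4-oxobut-2-en-1-yl]-6-methylidenedecahydronaphthalene-1-carboxylate | O=C/C(C)=C/C[C@@H]1C(=C)CC[C@H]2[C@@]1(C)[C@@H](OC(C)=O)CC[C@@]2(C)C(=O)OC | intermediate
21 | methyl (1R,4S,4aS,5R,8aS)-4-(acetyloxy)-1,4a-dimethyl-6-methylidene-5-[(2E)-3-methylpenta-2,4-dien-1-yl]decahydronaphthalene-1-carboxylate (CNP0235031.1) | C=C/C(C)=C/C[C@@H]1C(=C)CC[C@H]2[C@@]1(C)[C@@H](OC(C)=O)CC[C@@]2(C)C(=O)OC | target

Total step count: 14. Longest linear sequence: 14 steps (1 → 21).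

**Steps most likely to fail**

Step 11. The six-membered closure is slower than the usual five-membered one, so the silyl group may be lost before the C–C bond forms, methanol may add to the gold-activated alkyne, and facial discrimination at C9 may be poor or eroded by enolisation of the product. The fallback replaces the polar closure by a radical one and sets out from 15. Bu3SnH and AIBN in hot benzene add a stannyl radical to the terminal alkyne carbon C17; the C8 vinyl radical closes 6-exo onto C9 of the enol ether and the α-silyloxy radical at C11 is reduced, giving the vinylstannane silyl ether F1. Aqueous HCl in THF removes tin and silicon to give the C11 alcohol F2. Oxidation with Dess–Martin periodinane buffered with NaHCO3 returns to 16.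

Step 3. Facial discrimination or endo preference may be insufficient with this trisubstituted diene, and Mukaiyama-type addition of the dienol ether to the formyl group may compete with cycloaddition. The fallback sets out from 5 and uses a two-point-binding dienophile, creating the quaternary C4 afterwards. Cycloaddition with 3-acryloyl-1,3-oxazolidin-2-one, catalysed by [Cu((R,R)-t-Bu-box)](SbF6)2 (antipode chosen for the C5 configuration of 7), gives the imide F3, in which only C5 matters. MeOMgBr in MeOH gives the methyl ester F4. LDA (2.2 equiv, one being consumed by the alkyne C–H) and MeI (1 equiv) at −78 °C methylate the ester enolate anti to the C5 chain to give the quaternary ester F5, independent of the endo/exo outcome. TASF and allyl bromide, as in step 4, then return directly to 11.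

Step 12. The basic ylide may deprotonate the doubly activated C9–H of the hindered aldehyde faster than it adds, leading to epimerisation at C9 or migration of the alkene into conjugation. The fallback avoids carbanionic reagents and sets out from 16. NaBH4 in MeOH at 0 °C gives the C11 alcohol F2. I2, PPh3 and imidazole give the iodide F6. Zinc insertion (Zn, LiCl, THF) and Negishi coupling with vinyl bromide under Pd(PPh3)4 give the C9 allyl compound F7. Cross-metathesis with methacrolein (second-generation Hoveyda–Grubbs catalyst) returns to 20; the hindered exocyclic methylene should not take part.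

Further compounds
F1 | step 11 | methyl 4-(acetyloxy)-1,4a-dimethyl-6-[(tributylstannyl)methylidene]-5-{[(triisopropylsilyl)oxy]methyl}decahydronaphthalene-1-carboxylate, ring configuration as in 16, alkene geometry mixed | CC(C)[Si](C(C)C)(C(C)C)OC[C@@H]1C(=C[Sn](CCCC)(CCCC)CCCC)CC[C@H]2[C@@]1(C)[C@@H](OC(C)=O)CC[C@@]2(C)C(=O)OC
F2 | step 11 | methyl 4-(acetyloxy)-5-(hydroxymethyl)-1,4a-dimethyl-6-methylidenedecahydronaphthalene-1-carboxylate, configuration as in 16 (C11 alcohol) | OC[C@@H]1C(=C)CC[C@H]2[C@@]1(C)[C@@H](OC(C)=O)CC[C@@]2(C)C(=O)OC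
F3 | step 3 | 3-{[2-(but-3-yn-1-yl)-3-methyl-4-(triisopropylsilyloxy)cyclohex-3-en-1-yl]carbonyl}-1,3-oxazolidin-2-one, C5 as in 7, acyl group cis to the chain | C#CCC[C@H]1C(C)=C(O[Si](C(C)C)(C(C)C)C(C)C)CC[C@H]1C(=O)N1CCOC1=O
F4 | step 3 | methyl 2-(but-3-yn-1-yl)-3-methyl-4-(triisopropylsilyloxy)cyclohex-3-ene-1-carboxylate, C5 as in 7 | C#CCC[C@H]1C(C)=C(O[Si](C(C)C)(C(C)C)C(C)C)CC[C@H]1C(=O)OC
F5 | step 3 | methyl 2-(but-3-yn-1-yl)-1,3-dimethyl-4-(triisopropylsilyloxy)cyclohex-3-ene-1-carboxylate, C4 and C5 as in 7 | C#CCC[C@H]1C(C)=C(O[Si](C(C)C)(C(C)C)C(C)C)CC[C@@]1(C)C(=O)OC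
F6 | step 12 | methyl 4-(acetyloxy)-5-(iodomethyl)-1,4a-dimethyl-6-methylidenedecahydronaphthalene-1-carboxylate, configuration as in 16 | IC[C@@H]1C(=C)CC[C@H]2[C@@]1(C)[C@@H](OC(C)=O)CC[C@@]2(C)C(=O)OC
F7 | step 12 | methyl 4-(acetyloxy)-1,4a-dimethyl-6-methylidene-5-(prop-2-en-1-yl)decahydronaphthalene-1-carboxylate, configuration as in 18 | C=CC[C@@H]1C(=C)CC[C@H]2[C@@]1(C)[C@@H](OC(C)=O)CC[C@@]2(C)C(=O)OC
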